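**Retrosynthetic overview**

1. Locants: chromanone half O1, C2 (ketal carbon), C3, C4 (C=O), C4a–C8a (ring A; ring C is the pyranone). Flavan half primed: O1', C2', C3', C4', C4a'–C8a' (ring A'). Ring F is the furan O7'–C2–C3–C8'–C7'.
2. The target comes from its penta-O-benzyl ether by a last hydrogenolysis.
3. Ring C is cut at C4–C4a and at O1, which gives a 3,5-bis(benzyloxy)aryne (ring A) and a flat 2-arylbenzofuran-3-carboxamide that already holds rings F and A' and the (2'R) flavan ring. The enabling feature is that C2 is the β-carbon of the furan C2=C3–C4(=O) unit of ring F, while O1 and C4 sit on the adjacent carbons C8a and C4a of the 1,3,5-trioxygenated ring A, the 1,2-pattern an aryne delivers, polarised by the oxygen on C5.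
4. In the key step the amide oxygen becomes O1, C4a closes onto C4, the ketal forms by 6π closure of O1 onto C2, and the amine of the amide, 2-(methoxymethyl)pyrrolidine, leaves as the auxiliary that steers the protonation of C3, so C2 and C3 are set together.
5. Ring order: ring F first (iodocyclisation of a symmetric tolane), then the flavan pyran ring on ring A' (formylation, aldol, two reductions, Mitsunobu closure), then ring C last; ring A arrives as an aryne made from 3,5-bis(benzyloxy)phenol.

Key step: step 13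

The sense of induction by the pyrrolidine amide in step 13 is not asserted; whichever enantiomer of the amine a trial shows to favour the (2S,3S) ketal is used in step 4.

**Route**

Step 1
Reactants: 1 1,3,5-tris(benzyloxy)benzene
Product: 2 1,3,5-tris(benzyloxy)-2-iodobenzene
Conditions: NIS (1.05 equiv), MeCN, 0 °C to rt
Reagents that add atoms: N-iodosuccinimide, O=C1CCC(=O)N1I
Why: Electrophilic aromatic iodination; the three free ring positions of the C3-symmetric triether are equivalent, so monoiodination should give one product.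

Step 2
Reactants: 2 1,3,5-tris(benzyloxy)-2-iodobenzene; 3 1-(benzyloxy)-4-ethynylbenzene
Product: 4 1,3,5-tris(benzyloxy)-2-{[4-(benzyloxy)phenyl]ethynyl}benzene
Conditions: PdCl2(PPh3)2 (5 mol%), CuI (10 mol%), Et3N, DMF, 70 °C
Reagents that add atoms: none
Why: Sonogashira coupling; heating should overcome the slow oxidative addition of the electron-rich, di-ortho-substituted iodide.

Step 3
Reactants: 4 1,3,5-tris(benzyloxy)-2-{[4-(benzyloxy)phenyl]ethynyl}benzene
Product: 5 4,6-bis(benzyloxy)-2-[4-(benzyloxy)phenyl]-3-iodo-1-benzofuran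
Conditions: I2 (1.5 equiv), CH2Cl2, rt
Reagents that add atoms: iodine, II
Why: Electrophilic iodocyclisation of an ortho-alkynyl aryl ether: one of the two equivalent ortho benzyloxy oxygens attacks the iodonium-activated alkyne (5-endo-dig) and iodide removes the benzyl group from the oxonium ion, so ring F forms without a regiochemical choice.

Step 4
Reactants: 5 4,6-bis(benzyloxy)-2-[4-(benzyloxy)phenyl]-3-iodo-1-benzofuran; 6 2-(methoxymethyl)pyrrolidine (the enantiomer that delivers the (2S,3S) ketal in step 13)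
Product: 7 {4,6-bis(benzyloxy)-2-[4-(benzyloxy)phenyl]-1-benzofuran-3-yl}[2-(methoxymethyl)pyrrolidin-1-yl]methanone
Conditions: Pd(OAc)2 (5 mol%), Xantphos (10 mol%), CO (1 atm), Et3N, toluene, 90 °C
Reagents that add atoms: carbon monoxide, [C-]#[O+]
Why: Palladium-catalysed aminocarbonylation of the heteroaryl iodide (oxidative addition, CO insertion, aminolysis of the acylpalladium), which brings in the future C4 together with the chiral amine.

Step 5
Reactants: 7 {4,6-bis(benzyloxy)-2-[4-(benzyloxy)phenyl]-1-benzofuran-3-yl}[2-(methoxymethyl)pyrrolidin-1-yl]methanone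
Product: 8 {6-(benzyloxy)-2-[4-(benzyloxy)phenyl]-4-hydroxy-1-benzofuran-3-yl}[2-(methoxymethyl)pyrrolidin-1-yl]methanone
Conditions: BCl3 (1.2 equiv), CH2Cl2, −78 °C; then H2O
Reagents that add atoms: none
Why: Chelation-controlled ether cleavage: BCl3 held by the amide oxygen should remove only the neighbouring peri benzyl ether on benzofuran C4, as in the selective 5-O-debenzylation of flavones.

Step 6
Reactants: 8 {6-(benzyloxy)-2-[4-(benzyloxy)phenyl]-4-hydroxy-1-benzofuran-3-yl}[2-(methoxymethyl)pyrrolidin-1-yl]methanone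
Product: 9 6-(benzyloxy)-2-[4-(benzyloxy)phenyl]-4-hydroxy-3-{[2-(methoxymethyl)pyrrolidin-1-yl]carbonyl}-1-benzofuran-5-carbaldehyde
Conditions: MgCl2, Et3N, (CH2O)n, MeCN, reflux
Reagents that add atoms: paraformaldehyde (as formaldehyde), C=O
Why: Magnesium-mediated ortho-formylation of a phenol (Casnati–Skattebøl reaction): formaldehyde is delivered inside the magnesium phenoxide to benzofuran C5, the only free position ortho to the hydroxyl, and a second equivalent accepts hydride.

Step 7
Reactants: 9 6-(benzyloxy)-2-[4-(benzyloxy)phenyl]-4-hydroxy-3-{[2-(methoxymethyl)pyrrolidin-1-yl]carbonyl}-1-benzofuran-5-carbaldehyde; 10 1-[4-(benzyloxy)phenyl]ethan-1-one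
Product: 11 (2E)-3-(6-(benzyloxy)-2-[4-(benzyloxy)phenyl]-4-hydroxy-3-{[2-(methoxymethyl)pyrrolidin-1-yl]carbonyl}-1-benzofuran-5-yl)-1-[4-(benzyloxy)phenyl]prop-2-en-1-one
Conditions: KOH, EtOH–THF–H2O, rt
Reagents that add atoms: none
Why: Claisen–Schmidt aldol condensation of the non-enolisable aldehyde with the methyl ketone; dehydration should give the conjugated (E)-enone.

Step 8
Reactants: 11 (2E)-3-(6-(benzyloxy)-2-[4-(benzyloxy)phenyl]-4-hydroxy-3-{[2-(methoxymethyl)pyrrolidin-1-yl]carbonyl}-1-benzofuran-5-yl)-1-[4-(benzyloxy)phenyl]prop-2-en-1-one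
Product: 12 3-(6-(benzyloxy)-2-[4-(benzyloxy)phenyl]-4-hydroxy-3-{[2-(methoxymethyl)pyrrolidin-1-yl]carbonyl}-1-benzofuran-5-yl)-1-[4-(benzyloxy)phenyl]propan-1-one
Conditions: H2 (1 atm), Pd/C, Ph2S (cat.), EtOAc, rt
Reagents that add atoms: none
Why: Chemoselective catalytic hydrogenation of the enone C=C; sulfide-poisoned palladium on carbon should leave the benzyl ethers, the aryl ketone and the benzofuran untouched.

Step 9
Reactants: 12 3-(6-(benzyloxy)-2-[4-(benzyloxy)phenyl]-4-hydroxy-3-{[2-(methoxymethyl)pyrrolidin-1-yl]carbonyl}-1-benzofuran-5-yl)-1-[4-(benzyloxy)phenyl]propan-1-one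
Product: 13 {6-(benzyloxy)-2-[4-(benzyloxy)phenyl]-5-{(3S)-3-[4-(benzyloxy)phenyl]-3-hydroxypropyl}-4-hydroxy-1-benzofuran-3-yl}[2-(methoxymethyl)pyrrolidin-1-yl]methanone
Conditions: (R)-Me-CBS (20 mol%), BH3·SMe2 (3 equiv), THF, −20 °C; then MeOH, H2O
Reagents that add atoms: none
Why: Corey–Bakshi–Shibata reduction: with the aryl group as the large substituent the (R)-oxazaborolidine should give the (S)-carbinol (as it does with acetophenone), which sets the future C2' before its inversion.

Step 10
Reactants: 13 {6-(benzyloxy)-2-[4-(benzyloxy)phenyl]-5-{(3S)-3-[4-(benzyloxy)phenyl]-3-hydroxypropyl}-4-hydroxy-1-benzofuran-3-yl}[2-(methoxymethyl)pyrrolidin-1-yl]methanone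
Product: 14 {(2R)-5-(benzyloxy)-2,8-bis[4-(benzyloxy)phenyl]-3,4-dihydro-2H-furo[2,3-h]chromen-9-yl}[2-(methoxymethyl)pyrrolidin-1-yl]methanone
Conditions: PPh3, DIAD, toluene, 0 °C
Reagents that add atoms: none
Why: Intramolecular Mitsunobu etherification (6-exo-tet): the phenol displaces the activated benzylic hydroxyl by SN2 with inversion, which closes the pyran ring of the flavan and turns the (S)-carbinol into (2R).

Step 11
Reactants: 15 3,5-bis(benzyloxy)phenol
Product: 16 3,5-bis(benzyloxy)-2-bromophenol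
Conditions: NBS (1.0 equiv), i-Pr2NH (10 mol%), CH2Cl2, −78 to 0 °C
Reagents that add atoms: N-bromosuccinimide, O=C1CCC(=O)N1Br
Why: Amine-catalysed ortho-selective bromination of a phenol with NBS: the N-bromoamine is guided by hydrogen bonding to the hydroxyl, so bromine should enter between OH and OBn and not at the more hindered carbon between the two ethers.

Step 12
Reactants: 16 3,5-bis(benzyloxy)-2-bromophenol
Product: 19 3,5-bis(benzyloxy)-2-(trimethylsilyl)phenyl trifluoromethanesulfonate, via silyl ether 17 (not isolated), via lithium phenolate 18 (not isolated)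
Conditions: (Me3Si)2NH, THF, 70 °C, then evaporation; n-BuLi, THF, −100 °C; Tf2O, −100 °C to rt
Reagents that add atoms: hexamethyldisilazane, C[Si](C)(C)N[Si](C)(C)C; trifluoromethanesulfonic anhydride, O=S(=O)(OS(=O)(=O)C(F)(F)F)C(F)(F)F
Why: Standard preparation of an ortho-silylaryl triflate: O-silylation, bromine–lithium exchange followed by 1,3-O-to-C silyl migration (retro-Brook rearrangement), and triflation of the resulting phenolate.

Step 13
Reactants: 14 {(2R)-5-(benzyloxy)-2,8-bis[4-(benzyloxy)phenyl]-3,4-dihydro-2H-furo[2,3-h]chromen-9-yl}[2-(methoxymethyl)pyrrolidin-1-yl]methanone; 19 3,5-bis(benzyloxy)-2-(trimethylsilyl)phenyl trifluoromethanesulfonate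
Product: 24 penta-O-benzyl ether of the target (2S,3S,2'R), via aryne 20 (not isolated), via benzoxete aminal 21 (not isolated), via iminium phenolate 22 (not isolated), via enamine ketal 23 (not isolated)
Conditions: CsF (3 equiv), MeCN–toluene, rt, slow addition of 19 (1.5 equiv); then AcOH, THF, −40 °C; then H2O, 0 °C
Reagents that add atoms: water, O
Why: Proposed new method: fluoride turns 19 into aryne 20, the oxygen of the twisted tertiary amide 14 adds to the aryne carbon remote from the flanking benzyloxy group, and the aryl carbon next to that group closes onto the resulting iminium carbon (stepwise [2+2], 4-exo-trig), which forms the C4–C4a bond in benzoxete aminal 21; the closest known reaction types are the insertion of arynes into the C=O bond of formamides, the aryne/enal route to 2H-chromenes and the aryne/α,β-unsaturated acid route to 4-chromanones, which all start with this 1,2-capture. Retro-4π opening of 21 gives iminium phenolate 22, and its phenolate oxygen, now O1, adds to the iminium-activated C2 of the benzofuran (thermal oxa-6π closure, 6-endo), so that 21 expands to ring C and the diaryl ketal appears in the neutral enamine ketal 23, a dearomatising closure that the corresponding ketone would not undergo. Acetic acid then protonates C3 of 23 on the face syn to the C2 aryl group, the only face that leads to the unstrained cis-fused 5/6 system, and water hydrolyses the iminium to the C4 ketone and sets auxiliary 6 free. Because 23 and 22 interconvert by ring opening and closure, both C2 epimers of 23 are in equilibrium and should drain through the one whose C3 face is left open by the methoxymethyl arm of the pyrrolidine, so that C2 and C3 are set together under auxiliary control (dynamic, Curtin–Hammett) and independently of the remote C2'. The step needs the oxygen on the aryne carbon distal to the 3-benzyloxy group, which the polarisation of 3-alkoxyarynes secures, and it needs the amide oxygen as the only good nucleophile, which full benzyl protection secures.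

Step 14
Reactants: 24 penta-O-benzyl ether of the target (2S,3S,2'R)
Product: 25 CNP0179743.1 (2S,3S,2'R)
Conditions: H2 (1 atm), Pd(OH)2/C, EtOAc–MeOH, rt
Reagents that add atoms: none
Why: Hydrogenolysis of the five benzyl ethers under neutral conditions, the usual last step for benzyl-protected A-type proanthocyanidin ketals, which should leave the diaryl ketal, the ketone and the three stereocentres untouched.

**Compound list**

1 | 1,3,5-tris(benzyloxy)benzene | c1(OCc2ccccc2)cc(OCc2ccccc2)cc(OCc2ccccc2)c1 | starting material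
2 | 1,3,5-tris(benzyloxy)-2-iodobenzene | Ic1c(OCc2ccccc2)cc(OCc2ccccc2)cc1OCc1ccccc1 | intermediate
3 | 1-(benzyloxy)-4-ethynylbenzene | C#Cc1ccc(OCc2ccccc2)cc1 | starting material
4 | 1,3,5-tris(benzyloxy)-2-{[4-(benzyloxy)phenyl]ethynyl}benzene | c1ccc(COc2ccc(C#Cc3c(OCc4ccccc4)cc(OCc4ccccc4)cc3OCc3ccccc3)cc2)cc1 | intermediate
5 | 4,6-bis(benzyloxy)-2-[4-(benzyloxy)phenyl]-3-iodo-1-benzofuran | Ic1c(-c2ccc(OCc3ccccc3)cc2)oc2cc(OCc3ccccc3)cc(OCc3ccccc3)c12 | intermediate
6 | 2-(methoxymethyl)pyrrolidine (one enantiomer; hand of the amine not drawn here or in the compounds that carry it) | COCC1CCCN1 | starting material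
7 | {4,6-bis(benzyloxy)-2-[4-(benzyloxy)phenyl]-1-benzofuran-3-yl}[2-(methoxymethyl)pyrrolidin-1-yl]methanone | COCC1CCCN1C(=O)c1c(-c2ccc(OCc3ccccc3)cc2)oc2cc(OCc3ccccc3)cc(OCc3ccccc3)c12 | intermediate
8 | {6-(benzyloxy)-2-[4-(benzyloxy)phenyl]-4-hydroxy-1-benzofuran-3-yl}[2-(methoxymethyl)pyrrolidin-1-yl]methanone | COCC1CCCN1C(=O)c1c(-c2ccc(OCc3ccccc3)cc2)oc2cc(OCc3ccccc3)cc(O)c12 | intermediate
9 | 6-(benzyloxy)-2-[4-(benzyloxy)phenyl]-4-hydroxy-3-{[2-(methoxymethyl)pyrrolidin-1-yl]carbonyl}-1-benzofuran-5-carbaldehyde | COCC1CCCN1C(=O)c1c(-c2ccc(OCc3ccccc3)cc2)oc2cc(OCc3ccccc3)c(C=O)c(O)c12 | intermediate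
10 | 1-[4-(benzyloxy)phenyl]ethan-1-one | CC(=O)c1ccc(OCc2ccccc2)cc1 | starting material
11 | (2E)-3-(6-(benzyloxy)-2-[4-(benzyloxy)phenyl]-4-hydroxy-3-{[2-(methoxymethyl)pyrrolidin-1-yl]carbonyl}-1-benzofuran-5-yl)-1-[4-(benzyloxy)phenyl]prop-2-en-1-one | COCC1CCCN1C(=O)c1c(-c2ccc(OCc3ccccc3)cc2)oc2cc(OCc3ccccc3)c(/C=C/C(=O)c3ccc(OCc4ccccc4)cc3)c(O)c12 | intermediate
12 | 3-(6-(benzyloxy)-2-[4-(benzyloxy)phenyl]-4-hydroxy-3-{[2-(methoxymethyl)pyrrolidin-1-yl]carbonyl}-1-benzofuran-5-yl)-1-[4-(benzyloxy)phenyl]propan-1-one | COCC1CCCN1C(=O)c1c(-c2ccc(OCc3ccccc3)cc2)oc2cc(OCc3ccccc3)c(CCC(=O)c3ccc(OCc4ccccc4)cc3)c(O)c12 | intermediate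
13 | {6-(benzyloxy)-2-[4-(benzyloxy)phenyl]-5-{(3S)-3-[4-(benzyloxy)phenyl]-3-hydroxypropyl}-4-hydroxy-1-benzofuran-3-yl}[2-(methoxymethyl)pyrrolidin-1-yl]methanone | COCC1CCCN1C(=O)c1c(-c2ccc(OCc3ccccc3)cc2)oc2cc(OCc3ccccc3)c(CC[C@H](O)c3ccc(OCc4ccccc4)cc3)c(O)c12 | intermediate
14 | {(2R)-5-(benzyloxy)-2,8-bis[4-(benzyloxy)phenyl]-3,4-dihydro-2H-furo[2,3-h]chromen-9-yl}[2-(methoxymethyl)pyrrolidin-1-yl]methanone | COCC1CCCN1C(=O)c1c(-c2ccc(OCc3ccccc3)cc2)oc2cc(OCc3ccccc3)c3c(c12)O[C@@H](c1ccc(OCc2ccccc2)cc1)CC3 | intermediate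
15 | 3,5-bis(benzyloxy)phenol | Oc1cc(OCc2ccccc2)cc(OCc2ccccc2)c1 | starting material
16 | 3,5-bis(benzyloxy)-2-bromophenol | Oc1cc(OCc2ccccc2)cc(OCc2ccccc2)c1Br | intermediate
17 | {[3,5-bis(benzyloxy)-2-bromophenyl]oxy}trimethylsilane (silyl ether, in flask) | C[Si](C)(C)Oc1cc(OCc2ccccc2)cc(OCc2ccccc2)c1Br | intermediate
18 | lithium 3,5-bis(benzyloxy)-2-(trimethylsilyl)phenolate (in flask) | [Li+].[O-]c1cc(OCc2ccccc2)cc(OCc2ccccc2)c1[Si](C)(C)C | intermediate
19 | 3,5-bis(benzyloxy)-2-(trimethylsilyl)phenyl trifluoromethanesulfonate | O=S(=O)(Oc1cc(OCc2ccccc2)cc(OCc2ccccc2)c1[Si](C)(C)C)C(F)(F)F | intermediate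
20 | 3,5-bis(benzyloxy)benzyne (aryne, in flask) | C1#CC(OCc2ccccc2)=CC(OCc2ccccc2)=C1 | intermediate
21 | benzoxete aminal (in flask): 2H-benzoxete whose C2 (future C4) carries the pyrrolidine nitrogen and the benzofuran-3-yl group of 14, with benzyloxy groups on the future C5 and C7; configuration at the aminal carbon open | COCC1CCCN1C1(Oc2cc(OCc3ccccc3)cc(OCc3ccccc3)c21)c1c(-c2ccc(OCc3ccccc3)cc2)oc2cc(OCc3ccccc3)c3c(c12)O[C@@H](c1ccc(OCc2ccccc2)cc1)CC3 | intermediate
22 | iminium phenolate (in flask): pyrrolidinium ylidene of the ketone between benzofuran C3 of 14 and a 2-oxido-4,6-bis(benzyloxy)phenyl ring | COCC1CCC[N+]1=C(c1c(OCc2ccccc2)cc(OCc2ccccc2)cc1[O-])c1c(-c2ccc(OCc3ccccc3)cc2)oc2cc(OCc3ccccc3)c3c(c12)O[C@@H](c1ccc(OCc2ccccc2)cc1)CC3 | intermediate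
23 | enamine ketal (in flask): 24 with C3=C4 and the pyrrolidine nitrogen on C4 in place of the C4 ketone and H3, ketal C2 configured as in 24 | COCC1CCCN1C1=C2c3c(O[C@]2(c2ccc(OCc4ccccc4)cc2)Oc2cc(OCc4ccccc4)cc(OCc4ccccc4)c12)cc(OCc2ccccc2)c2CC[C@H](c4ccc(OCc5ccccc5)cc4)Oc32 | intermediate
24 | penta-O-benzyl ether of the target, (2S,3S,2'R); benzyl on O5, O7, O5' and on the 4-oxygen of each of the two aryl groups at C2 and C2' | O=C1c2c(OCc5ccccc5)cc(OCc5ccccc5)cc2O[C@@]2(c3ccc(OCc5ccccc5)cc3)Oc3cc(OCc5ccccc5)c4c(c3[C@@H]12)O[C@@H](c1ccc(OCc5ccccc5)cc1)CC4 | intermediate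
25 | CNP0179743.1, (2S,3S,2'R): cis-fused ketal of a 5,7-dihydroxychroman-4-one (4-hydroxyphenyl on C2) with a (2'R)-5'-hydroxy-2'-(4-hydroxyphenyl)chroman, joined by C2–O7' and C3–C8' | O=C1c2c(O)cc(O)cc2O[C@@]2(c3ccc(O)cc3)Oc3cc(O)c4c(c3[C@@H]12)O[C@@H](c1ccc(O)cc1)CC4 | target

**Step count and risks**

Total steps: 14. Longest linear sequence: 12 (steps 1–10, 13, 14).

Steps most likely to fail:

1. Step 13 (Proposed new method). The aryl anion formed after O-arylation may be protonated before it closes onto the iminium carbon, which would lead to an aryl ester after hydrolysis. The enamine ketal 23 may also reopen to the iminium phenolate 22 during protonation, so that hydrolysis returns the aromatic 3-aroylbenzofuran with loss of the ketal. Facial discrimination by the auxiliary may be low. The fallback uses known reaction types and sets out from 14. Reduction of the tertiary amide with Cp2Zr(H)Cl (THF, rt) should give (2R)-5-(benzyloxy)-2,8-bis[4-(benzyloxy)phenyl]-3,4-dihydro-2H-furo[2,3-h]chromene-9-carbaldehyde F1. Its reaction with the aryne from 19 (CsF, MeCN) follows the known aryne/unsaturated aldehyde route to 2H-chromenes ([2+2], ring opening, oxa-6π closure onto the furan C2=C3 bond) and should give the 2H-chromene ketal F2, which carries no donor on C4 and cannot reopen. Hydroboration and oxidation (BH3·THF, then NaBO3) should place hydroxyl on C4 and hydrogen on C3 to give the C4 alcohol F3, and Dess–Martin oxidation comes back to the route at 24. This sequence has no auxiliary, so the two cis-fused C2/C3 diastereomers would have to be separated by chromatography.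

2. Step 10. Ionisation of the activated p-benzyloxybenzylic carbinol (SN1 leakage) would erode the configuration at C2'. The fallback sets out from 12: acid-catalysed cyclodehydration (TsOH, toluene, reflux) of the ketone with the neighbouring phenol should give the 2-aryl-4H-chromene F4, and iridium-catalysed asymmetric hydrogenation of this cyclic enol ether ([Ir(cod)(t-Bu-PHOX)]B[C6H3(CF3)2]4, ligand enantiomer chosen for 2R, H2, CH2Cl2) comes back to the route at 14 without passing through a benzylic leaving group.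

3. Step 5. Chelation may not discriminate enough, with cleavage of further benzyl ethers or of the methyl ether of the auxiliary. The fallback sets out from 7: hydrogenolysis of all three benzyl ethers (H2, Pd/C, EtOAc–MeOH) should give the triol F5, and alkylation with two equivalents of benzyl bromide (K2CO3, acetone) should spare the hydroxyl on benzofuran C4, which is hydrogen-bonded to the amide carbonyl, and comes back to the route at 8.

**Further compounds**

F1 | step 13 | (2R)-5-(benzyloxy)-2,8-bis[4-(benzyloxy)phenyl]-3,4-dihydro-2H-furo[2,3-h]chromene-9-carbaldehyde | O=Cc1c(-c2ccc(OCc3ccccc3)cc2)oc2cc(OCc3ccccc3)c3c(c12)O[C@@H](c1ccc(OCc2ccccc2)cc1)CC3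
F2 | step 13 | 2H-chromene ketal: 24 with C3=C4 and hydrogen on C4 in place of the ketone and H3, ketal C2 as in 24 | C1=C2c3c(O[C@]2(c2ccc(OCc4ccccc4)cc2)Oc2cc(OCc4ccccc4)cc(OCc4ccccc4)c12)cc(OCc2ccccc2)c2CC[C@H](c4ccc(OCc5ccccc5)cc4)Oc32
F3 | step 13 | C4 alcohol of 24 (hydroxyl on C4 in place of the ketone, configuration at C4 open) | OC1c2c(OCc5ccccc5)cc(OCc5ccccc5)cc2O[C@@]2(c3ccc(OCc5ccccc5)cc3)Oc3cc(OCc5ccccc5)c4c(c3[C@@H]12)O[C@@H](c1ccc(OCc5ccccc5)cc1)CC4
F4 | step 10 | {5-(benzyloxy)-2,8-bis[4-(benzyloxy)phenyl]-4H-furo[2,3-h]chromen-9-yl}[2-(methoxymethyl)pyrrolidin-1-yl]methanone | COCC1CCCN1C(=O)c1c(-c2ccc(OCc3ccccc3)cc2)oc2cc(OCc3ccccc3)c3c(c12)OC(c1ccc(OCc2ccccc2)cc1)=CC3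
F5 | step 5 | [4,6-dihydroxy-2-(4-hydroxyphenyl)-1-benzofuran-3-yl][2-(methoxymethyl)pyrrolidin-1-yl]methanone | COCC1CCCN1C(=O)c1c(-c2ccc(O)cc2)oc2cc(O)cc(O)c12
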